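**Retrosynthetic overview**
1. Target 11 comes from pentabenzyl ether 10 by O-debenzylation; the C3–O and C4–O bonds of the lower unit come from OsO4 syn-dihydroxylation of the 2H-chromene in 9, anti to its 2-aryl group.
2. 9 comes from epoxide 7 and flavenol 5: the C4–C6 interflavan bond forms by boron-templated syn opening of the oxirane, and the upper C3–O bond comes from DMDO epoxidation of 6.
3. 5 (and its benzyl ether 6) comes from chalcone 3 by the key C2–O1 bond formation, an enantioselective dehydrative oxa-cyclisation that closes the pyran ring and sets C2; every other stereocentre is relayed from C2.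
4. 3 comes from 1 and 2 by Claisen–Schmidt condensation.
5. Ring order: the pyran ring of the monomer first (step 2, used for both units), then the oxirane on the upper unit (formed and opened in step 4); no later ring formation.

Assumption: the SMILES is read as 2,3-trans-3,4-cis in both units, (2R,3S,4S) each, joined C4(upper)–C6(lower); in step 2 the catalyst enantiomer that gives the (S)-flavene is meant (sense to be fixed by a first run).

**Route**

Step 1
Reactants: 1 2′,4′-dihydroxyacetophenone; 2 3,4-bis(benzyloxy)benzaldehyde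
Product: 3 (E)-3-[3,4-bis(benzyloxy)phenyl]-1-(2,4-dihydroxyphenyl)prop-2-en-1-one
Conditions: KOH (50% aq., excess), EtOH, rt, 48 h; then 1 M HCl to pH 5
Reagents that add atoms: none
Why: Claisen–Schmidt (crossed aldol) condensation; the non-enolisable aldehyde accepts the methyl ketone enolate and dehydration gives only the E-enone, with no stereocentre formed.

Step 2
Reactants: 3 (E)-3-[3,4-bis(benzyloxy)phenyl]-1-(2,4-dihydroxyphenyl)prop-2-en-1-one
Product: 5 (2S)-2-[3,4-bis(benzyloxy)phenyl]-2H-chromen-7-ol, via allylic alcohol 4 (not isolated)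
Conditions: (a) NaBH4, CeCl3·7H2O, MeOH–THF, −20 °C; pH 7 buffer, cold toluene extract used at once; (b) 3,3′-bis(2,4,6-triisopropylphenyl)-1,1′-binaphthyl-2,2′-diyl N-triflylphosphoramide (5 mol%, enantiomer giving the (S)-flavene), 4 Å MS, toluene, −60 °C, dark
Reagents that add atoms: none
Why: Proposed new method: enantioselective dehydrative oxa-cyclisation of a chalcone-derived 1,3-diarylallyl alcohol bearing a free resorcinol, run directly after a Luche-type 1,2-reduction; the strong chiral acid protonates the carbinol, water leaves, and the 1,3-diarylallyl cation (a protonated vinyl ortho-quinone methide) is held as a contact ion pair whose phosphoramide anion is hydrogen-bonded to the ortho OH, so O1 closes onto one enantiotopic face of the aryl-bearing allyl terminus (C2–O1 bond, pyran ring, C2 stereocentre) before the pair dissociates at −60 °C; closest known reaction type: chiral Brønsted acid (N-triflylphosphoramide) catalysed intramolecular asymmetric allylic substitution of ortho-hydroxyaryl allylic alcohols to 2H-chromenes, and the racemic NaBH4 reduction–cyclisation of 2′-hydroxychalcones to flav-3-enes, neither shown for an unprotected 2′,4′-dihydroxy substrate or as one telescoped enantioselective operation.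

Step 3
Reactants: 5 (2S)-2-[3,4-bis(benzyloxy)phenyl]-2H-chromen-7-ol (about one quarter of the batch)
Product: 6 (2S)-7-(benzyloxy)-2-[3,4-bis(benzyloxy)phenyl]-2H-chromene
Conditions: BnBr, K2CO3, DMF, rt, dark
Reagents that add atoms: benzyl bromide, BrCc1ccccc1
Why: Williamson ether synthesis on the only acidic OH; mild carbonate base and exclusion of light leave the C2 stereocentre of the 2H-chromene untouched.

Step 4
Reactants: 6 (2S)-7-(benzyloxy)-2-[3,4-bis(benzyloxy)phenyl]-2H-chromene; 5 (2S)-2-[3,4-bis(benzyloxy)phenyl]-2H-chromen-7-ol (3 equiv)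
Product: 9 (2S)-2-[3,4-bis(benzyloxy)phenyl]-6-{(2R,3S,4S)-7-(benzyloxy)-2-[3,4-bis(benzyloxy)phenyl]-3-hydroxychroman-4-yl}-2H-chromen-7-ol, via epoxide 7 (not isolated), via triaryl borate 8 (not isolated)
Conditions: (a) 6, DMDO (1.2 equiv), acetone–CH2Cl2, −30 °C, volatiles off cold; (b) 5 (3 equiv), B(OMe)3 (excess), toluene, 40 °C, repeated evaporation; (c) 7 in CH2Cl2 added to 8, −78 → −20 °C; aq. NaHCO3; excess 5 recovered
Reagents that add atoms: dimethyldioxirane (DMDO), CC1(C)OO1
Why: DMDO epoxidises the electron-rich chromene alkene on the face away from the 2-aryl group (C3–O bond, 2,3-trans), and the known syn-selective ring opening of aryl epoxides by triaryl borates (boron-templated ortho Friedel–Crafts alkylation through a contact ion pair) delivers C6 of a boron-bound aryloxide (ortho to O–B, para to O1, less hindered than C8) to benzylic C4 on the face of the departing oxygen, which sets C4 cis to the 3-OH.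

Step 5
Reactants: 9 (2S)-2-[3,4-bis(benzyloxy)phenyl]-6-{(2R,3S,4S)-7-(benzyloxy)-2-[3,4-bis(benzyloxy)phenyl]-3-hydroxychroman-4-yl}-2H-chromen-7-ol
Product: 10 (2R,3S,4S)-2-[3,4-bis(benzyloxy)phenyl]-6-{(2R,3S,4S)-7-(benzyloxy)-2-[3,4-bis(benzyloxy)phenyl]-3-hydroxychroman-4-yl}chromane-3,4,7-triol
Conditions: OsO4 (4 mol%), NMO (1.5 equiv), acetone–H2O 9:1, 0 °C → rt; aq. Na2SO3
Reagents that add atoms: OsO4, O=[Os](=O)(=O)=O; N-methylmorpholine N-oxide (NMO), C[N+]1([O-])CCOCC1; water, O
Why: Upjohn syn-dihydroxylation; OsO4 adds to the chromene face opposite the 2-aryl group, the established course for flav-3-enes, so both new C–O bonds (C3 and C4 of the lower unit) are set 2,3-trans-3,4-cis, and the upper unit has no alkene.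

Step 6
Reactants: 10 (2R,3S,4S)-2-[3,4-bis(benzyloxy)phenyl]-6-{(2R,3S,4S)-7-(benzyloxy)-2-[3,4-bis(benzyloxy)phenyl]-3-hydroxychroman-4-yl}chromane-3,4,7-triol
Product: 11 (2R,3S,4S)-2-(3,4-dihydroxyphenyl)-6-[(2R,3S,4S)-2-(3,4-dihydroxyphenyl)-3,7-dihydroxychroman-4-yl]chromane-3,4,7-triol
Conditions: H2 (1 atm), Pd(OH)2 on carbon (20 wt%), THF–MeOH, rt, 2 h; filtration under Ar; Sephadex LH-20 (EtOH)
Reagents that add atoms: none
Why: Catalytic hydrogenolysis cleaves the five aryl benzyl ethers far faster than the secondary benzylic C4–OH or the cyclic C2–O1 bonds under neutral conditions and touches no stereocentre.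

**Compound list**
1 | 2′,4′-dihydroxyacetophenone | CC(=O)c1ccc(O)cc1O | starting material
2 | 3,4-bis(benzyloxy)benzaldehyde | O=Cc1ccc(OCc2ccccc2)c(OCc2ccccc2)c1 | starting material
3 | (E)-3-[3,4-bis(benzyloxy)phenyl]-1-(2,4-dihydroxyphenyl)prop-2-en-1-one | O=C(/C=C/c1ccc(OCc2ccccc2)c(OCc2ccccc2)c1)c1ccc(O)cc1O | intermediate
4 | (E)-3-[3,4-bis(benzyloxy)phenyl]-1-(2,4-dihydroxyphenyl)prop-2-en-1-ol, racemic at the carbinol carbon | OC(/C=C/c1ccc(OCc2ccccc2)c(OCc2ccccc2)c1)c1ccc(O)cc1O | intermediate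
5 | (2S)-2-[3,4-bis(benzyloxy)phenyl]-2H-chromen-7-ol | Oc1ccc2c(c1)O[C@H](c1ccc(OCc3ccccc3)c(OCc3ccccc3)c1)C=C2 | intermediate
6 | (2S)-7-(benzyloxy)-2-[3,4-bis(benzyloxy)phenyl]-2H-chromene | C(c1ccccc1)Oc1ccc2c(c1)O[C@H](c1ccc(OCc3ccccc3)c(OCc3ccccc3)c1)C=C2 | intermediate
7 | (2R,3S,4S)-7-(benzyloxy)-2-[3,4-bis(benzyloxy)phenyl]-3,4-epoxychromane, oxirane trans to the 2-aryl group | C(c1ccccc1)Oc1ccc2c(c1)O[C@H](c1ccc(OCc3ccccc3)c(OCc3ccccc3)c1)[C@H]1O[C@@H]21 | intermediate
8 | tris{(2S)-2-[3,4-bis(benzyloxy)phenyl]-2H-chromen-7-yl} borate | B(Oc1ccc2c(c1)O[C@H](c1ccc(OCc3ccccc3)c(OCc3ccccc3)c1)C=C2)(Oc1ccc2c(c1)O[C@H](c1ccc(OCc3ccccc3)c(OCc3ccccc3)c1)C=C2)Oc1ccc2c(c1)O[C@H](c1ccc(OCc3ccccc3)c(OCc3ccccc3)c1)C=C2 | intermediate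
9 | (2S)-2-[3,4-bis(benzyloxy)phenyl]-6-{(2R,3S,4S)-7-(benzyloxy)-2-[3,4-bis(benzyloxy)phenyl]-3-hydroxychroman-4-yl}-2H-chromen-7-ol, upper unit 2,3-trans-3,4-cis | C(c1ccccc1)Oc1ccc2c(c1)O[C@H](c1ccc(OCc3ccccc3)c(OCc3ccccc3)c1)[C@@H](O)[C@H]2c1cc2c(cc1O)O[C@H](c1ccc(OCc3ccccc3)c(OCc3ccccc3)c1)C=C2 | intermediate
10 | (2R,3S,4S)-2-[3,4-bis(benzyloxy)phenyl]-6-{(2R,3S,4S)-7-(benzyloxy)-2-[3,4-bis(benzyloxy)phenyl]-3-hydroxychroman-4-yl}chromane-3,4,7-triol | C(c1ccccc1)Oc1ccc2c(c1)O[C@H](c1ccc(OCc3ccccc3)c(OCc3ccccc3)c1)[C@@H](O)[C@H]2c1cc2c(cc1O)O[C@H](c1ccc(OCc3ccccc3)c(OCc3ccccc3)c1)[C@@H](O)[C@H]2O | intermediate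
11 | (2R,3S,4S)-2-(3,4-dihydroxyphenyl)-6-[(2R,3S,4S)-2-(3,4-dihydroxyphenyl)-3,7-dihydroxychroman-4-yl]chromane-3,4,7-triol, both units 2,3-trans-3,4-cis | Oc1ccc2c(c1)O[C@H](c1ccc(O)c(O)c1)[C@@H](O)[C@H]2c1cc2c(cc1O)O[C@H](c1ccc(O)c(O)c1)[C@@H](O)[C@H]2O | target

**Step count**
Total steps: 6. Longest linear sequence: 6 (1/2 → 3 → 5 → 6 → 9 → 10 → 11; compound 5 enters twice, in steps 3 and 4).

**Steps most likely to fail**

Step 2 (the new cyclisation). The risks are racemic background closure of the very labile alcohol 4 and ion pairing at the para OH instead of the ortho OH, either of which erodes the ee. The fallback uses known chemistry, sets out from 3 and comes back at 5. Reduce 3 with NaBH4 in i-PrOH–THF and let crude 4 cyclise on acidification with AcOH, the standard racemic flav-3-ene synthesis from 2′-hydroxychalcones. This gives racemic 2-[3,4-bis(benzyloxy)phenyl]-2H-chromen-7-ol F1. Resolve F1 by preparative chromatography on a chiral stationary phase (amylose carbamate, supercritical CO2/MeOH); the (2S)-enantiomer is 5, and (2R)-2-[3,4-bis(benzyloxy)phenyl]-2H-chromen-7-ol F2 is set aside. Catalyst control is replaced by resolution.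

Step 4 (epoxidation and boron-templated coupling). The risks are rearrangement of the very reactive epoxide 7 to a ketone, attack at C8 or through oxygen, reaction of the chromene alkene of 5 with the benzylic cation, and incomplete borate formation (borane is avoided because it would hydroborate 5). The fallback sets out from 6 (with 5) and comes back at 9; it drops the boron template for the classical flavan-4-yl cation coupling. Dihydroxylate 6 (OsO4 cat., NMO) to (2R,3S,4S)-7-(benzyloxy)-2-[3,4-bis(benzyloxy)phenyl]chromane-3,4-diol F3. Ionise its benzylic 4-OH with BF3·OEt2 (cat.) in CH2Cl2 at −40 °C in the presence of 5 (3 equiv). Attack of C6 of 5 on the planar cation gives 9 together with the 3,4-trans C4 epimer of 9 F4, separated by preparative HPLC. Stereocontrol at C4 is lost in this fallback, so 9 is expected as the minor isomer.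

Step 6 (global debenzylation). The risks are hydrogenolysis or ionisation of the para-hydroxybenzylic C4–OH of the lower unit and self-condensation of 11 on handling. The fallback sets out from 10 and comes back at 11; it masks every hydroxyl before the hydrogenolysis. Silylate 10 (TBSOTf, 2,6-lutidine, CH2Cl2, 0 °C) to the tetrakis(tert-butyldimethylsilyl) ether of 10 F5. Hydrogenolyse the five benzyl ethers (H2, Pd(OH)2 on carbon, EtOAc) to the penta-O-debenzylated tetrasilyl ether F6; the benzylic C4–O is now a bulky silyl ether and the phenol para to it is capped, so neither hydrogenolysis nor quinone methide formation is open. Release 11 with TBAF buffered with AcOH in THF at 0 °C.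

Further compounds
F1 | step 2 | racemic 2-[3,4-bis(benzyloxy)phenyl]-2H-chromen-7-ol | Oc1ccc2c(c1)OC(c1ccc(OCc3ccccc3)c(OCc3ccccc3)c1)C=C2
F2 | step 2 | (2R)-2-[3,4-bis(benzyloxy)phenyl]-2H-chromen-7-ol | Oc1ccc2c(c1)O[C@@H](c1ccc(OCc3ccccc3)c(OCc3ccccc3)c1)C=C2
F3 | step 4 | (2R,3S,4S)-7-(benzyloxy)-2-[3,4-bis(benzyloxy)phenyl]chromane-3,4-diol | C(c1ccccc1)Oc1ccc2c(c1)O[C@H](c1ccc(OCc3ccccc3)c(OCc3ccccc3)c1)[C@@H](O)[C@H]2O
F4 | step 4 | 3,4-trans C4 epimer of 9, upper unit (2R,3S,4R) | C(c1ccccc1)Oc1ccc2c(c1)O[C@H](c1ccc(OCc3ccccc3)c(OCc3ccccc3)c1)[C@@H](O)[C@@H]2c1cc2c(cc1O)O[C@H](c1ccc(OCc3ccccc3)c(OCc3ccccc3)c1)C=C2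
F5 | step 6 | tetrakis(tert-butyldimethylsilyl) ether of 10 (silyl on the upper 3-OH and the lower 3-, 4- and 7-OH; configuration as in 10) | C(c1ccccc1)Oc1ccc2c(c1)O[C@H](c1ccc(OCc3ccccc3)c(OCc3ccccc3)c1)[C@@H](O[Si](C)(C)C(C)(C)C)[C@H]2c1cc2c(cc1O[Si](C)(C)C(C)(C)C)O[C@H](c1ccc(OCc3ccccc3)c(OCc3ccccc3)c1)[C@@H](O[Si](C)(C)C(C)(C)C)[C@H]2O[Si](C)(C)C(C)(C)C
F6 | step 6 | penta-O-debenzylated tetrasilyl ether (F5 with all five benzyl groups replaced by H) | Oc1ccc2c(c1)O[C@H](c1ccc(O)c(O)c1)[C@@H](O[Si](C)(C)C(C)(C)C)[C@H]2c1cc2c(cc1O[Si](C)(C)C(C)(C)C)O[C@H](c1ccc(O)c(O)c1)[C@@H](O[Si](C)(C)C(C)(C)C)[C@H]2O[Si](C)(C)C(C)(C)C
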